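**Retrosynthetic overview**

Labels: C1 ketone carbon; C2 CH bridgehead; C3=C4 alkene of the bicycle (methyl on C4); C5 fully substituted bridgehead; C6 (lactone O) to C9 the rest of ring B; C10 quaternary carbon with methyl; C11 lactone α-carbon; C1'H2–C2'H the saturated bridge; C3' first side-chain carbon.
Feature used: C5 and C10 are the β- and α-carbons of one enone inside the six-membered ring C1–C10–C5–C1'–C2'–C2, which is the ring of carvone, so a radical that bonds to C5 is handed on to C10.
Key disconnection: C4–C5 and C9–C10 together, by a radical cascade from the monocyclic alkenyl iodide 19 (iodopropenyl arm on C2, vinyl lactone on C5) to the tetracycle 20.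
19 from (S)-carvone: isopropenyl to ketal-masked acetyl; C2 arm by palladium-catalysed α'-alkenylation (as vinylsilane, later iodide); lactone by vinylogous Mukaiyama–Michael addition at C5, vinyl conjugate addition at C7, then Saegusa reoxidation.
Ring order: cyclohexenone (from carvone), γ-lactone, C3=C4 bridge of the bicyclo[2.2.2]octene, ring B; the side chain is finished last from the C2' acetyl by enol triflate formation and Negishi coupling.

Key step: step 10

Remark: isopropenyltrimethylsilane 5 is taken as a purchasable silane; the alkenyl halides are drawn as E isomers, but either geometry would serve because the C4 radical inverts before it cyclizes.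

**Route**

Step 1
Reactants: 1 (S)-(+)-carvone
Product: 3 (S)-5-acetyl-2-methylcyclohex-2-en-1-one, via methoxy hydroperoxide 2 (not isolated)
Conditions: O3, CH2Cl2/MeOH, −78 °C (Sudan Red 7B end point); Me2S, −78 → 23 °C
Reagents that add atoms: ozone, O=[O+][O-]
Why: Chemoselective ozonolysis, in which ozone attacks the electron-rich 1,1-disubstituted isopropenyl alkene much faster than the electron-poor enone alkene, and reductive work-up gives the methyl ketone without touching the stereocentre (future C2').

Step 2
Reactants: 3 (S)-5-acetyl-2-methylcyclohex-2-en-1-one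
Product: 4 (S)-2-methyl-5-(2-methyl-1,3-dioxolan-2-yl)cyclohex-2-en-1-one
Conditions: (Me3SiOCH2)2, Me3SiOTf (2 mol%), CH2Cl2, −78 °C; pyridine
Reagents that add atoms: 1,2-bis(trimethylsilyloxy)ethane, C[Si](C)(C)OCCO[Si](C)(C)C
Why: Noyori acetalization, in which aprotic silyl triflate catalysis at low temperature ketalizes the saturated methyl ketone and leaves the less electrophilic conjugated ketone, with no enolization toward C2'.

Step 3
Reactants: 5 isopropenyltrimethylsilane
Product: 7 (E)-(1-bromoprop-1-en-2-yl)trimethylsilane, via dibromide 6 (not isolated)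
Conditions: Br2, CH2Cl2, −78 °C; DBU, 0 → 23 °C
Reagents that add atoms: bromine, BrBr
Why: Bromination–dehydrobromination of a vinylsilane, in which anti addition of bromine is followed by E2 loss of the tertiary bromide with the more acidic bromomethyl hydrogen to give the β-bromovinylsilane.

Step 4
Reactants: 4 (S)-2-methyl-5-(2-methyl-1,3-dioxolan-2-yl)cyclohex-2-en-1-one; 7 (E)-(1-bromoprop-1-en-2-yl)trimethylsilane
Product: 10 cis-α'-alkenyl enone (C2 arm (E)-CH=C(CH3)SiMe3 cis to the dioxolanyl group on C2'), via lithium enolate 8 (not isolated), via lithium dienolate 9 (not isolated)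
Conditions: LiHMDS (2.2 equiv), THF, −78 °C; 7, Pd2(dba)3 (2.5 mol%), P(t-Bu)3 (6 mol%), PhMe, 23 °C; AcOH, −78 °C
Reagents that add atoms: none
Why: Palladium-catalysed α-alkenylation of a ketone enolate with an alkenyl bromide, in which the kinetic cross-conjugated enolate couples at C2, the second equivalent of base holds the more acidic product as its dienolate, and kinetic α-protonation anti to the pseudoaxial dioxolanyl group on C2' should place the arm cis to it (the less stable epimer that the cascade needs).

Step 5
Reactants: 11 3-methylfuran-2(5H)-one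
Product: 12 tert-butyldimethyl[(3-methylfuran-2-yl)oxy]silane
Conditions: t-BuMe2SiOTf, Et3N, CH2Cl2, 0 °C
Reagents that add atoms: tert-butyldimethylsilyl trifluoromethanesulfonate, CC(C)(C)[Si](C)(C)OS(=O)(=O)C(F)(F)F
Why: Soft enolization and O-silylation of the butenolide give the aromatic 2-silyloxyfuran, a vinylogous donor that reacts at its γ-carbon.

Step 6
Reactants: 10 cis-α'-alkenyl enone; 12 tert-butyldimethyl[(3-methylfuran-2-yl)oxy]silane
Product: 13 butenolide silyl enol ether (C1–OSi, C1=C10; butenolide carbon C6 bonded to C5, trans to the C2' and C2 substituents)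
Conditions: 12 (1.5 equiv), t-BuMe2SiOTf (10 mol%), CH2Cl2, −78 °C; Et3N
Reagents that add atoms: none
Why: Vinylogous Mukaiyama–Michael addition, in which the furan γ-carbon (future C6) attacks C5 of the silyl-activated enone on the face trans to the C2' and C2 substituents, a Diels–Alder-like endo alignment of furan over enone should set C6 relative to the transient C5 centre as required, and silyl transfer leaves the ketone masked as its silyl enol ether.

Step 7
Reactants: 13 butenolide silyl enol ether; 14 vinylmagnesium bromide
Product: 17 all-trans vinyl lactone silyl enol ether, via silyl ketene acetal 15 (not isolated), via C11-epimeric lactone 16 (not isolated)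
Conditions: 14 (2 equiv), CuBr·SMe2 (20 mol%), Me3SiCl, THF, −78 → −40 °C; aq NH4Cl; DBU (20 mol%), CH2Cl2, 23 °C
Reagents that add atoms: none
Why: Copper-catalysed conjugate addition of the Grignard reagent, accelerated by Me3SiCl, occurs only at the butenolide (the silyl enol ether is no acceptor) and anti to the C6 substituent, setting C7 trans to C6, and DBU equilibration of the enolizable C11 should converge on the all-trans lactone while C2 is not acidic at this stage.

Step 8
Reactants: 17 all-trans vinyl lactone silyl enol ether
Product: 18 vinylsilane enone (C1 ketone, C10=C5 restored)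
Conditions: Pd(OAc)2 (1.1 equiv), MeCN, 40 °C
Reagents that add atoms: none
Why: Saegusa–Ito oxidation, in which the palladium enolate at C10 loses the syn hydrogen of C5 to restore the tetrasubstituted enone, erasing the transient C5 centre and leaving C2, C6, C7 and C11 untouched.

Step 9
Reactants: 18 vinylsilane enone
Product: 19 alkenyl iodide enone (cascade precursor, E iodide)
Conditions: NIS (1.2 equiv), 2,6-lutidine, (CF3)2CHOH, 0 °C
Reagents that add atoms: N-iodosuccinimide, O=C1CCC(=O)N1I
Why: Electrophilic ipso-iododesilylation of the vinylsilane through the β-silyl cation exchanges silicon for iodine with retention under buffered conditions that leave the acidic C2 hydrogen alone, the enone alkene and the monosubstituted vinyl group being far less nucleophilic.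

Step 10
Reactants: 19 alkenyl iodide enone
Product: 20 tetracyclic ketal lactone (bicyclo[2.2.2]octenone, ring B and lactone complete)
Conditions: (Me3Si)3SiH (1.5 equiv, slow addition), Et3B (0.3 equiv), air, PhMe (0.005 M), 23 °C
Reagents that add atoms: none
Why: The silyl radical abstracts iodine from 19 and the σ-alkenyl radical at C4, which inverts rapidly so that the iodide geometry is irrelevant, adds to the enone β-carbon C5 (6-exo-trig counted through C2–C2'–C1') and closes the C3=C4 bridge of the bicyclo[2.2.2]octene. The tertiary, electrophilic α-keto radical then at C10 attacks the terminal CH2 (C9) of the vinyl group 6-endo-trig to close ring B, and the secondary C8 radical takes hydrogen from the silane and carries the chain. The closest known reaction type is the stannane- or silane-mediated alkenyl-radical conjugate cyclization followed by capture of the α-keto radical by a pendant alkene in a cascade. C5 is set by the tether, because the arm sits on C2 on the face cis to the C2' substituent (axial arm, equatorial dioxolanyl group) and can reach C5 only from that face. C10 is set by C6, because with the trans-disposed lactone a chair transition state with both lactone bonds equatorial exists only when C9 bonds to the lobe of C10 that is syn to the new C3=C4 bridge, and the alternative 5-exo closure at C8 would need a trans-fused bicyclo[3.3.0] lactone. The step needs both cyclizations to outrun 1,5-hydrogen transfer and premature reduction, which high dilution with slow addition of the slow hydrogen donor (Me3Si)3SiH, the polarity match of the α-keto radical with the unactivated alkene and the ketal mask of the side chain (no exomethylene to intercept the C4 radical) are meant to secure.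

Step 11
Reactants: 20 tetracyclic ketal lactone
Product: 21 tetracyclic methyl ketone (acetyl on C2')
Conditions: 1 M HCl, THF, 23 °C
Reagents that add atoms: water, O
Why: Acid-catalysed ketal hydrolysis frees the methyl ketone, and mild acid should leave C2' and the lactone untouched while the C1 ketone cannot enolize (C2 bridgehead, C10 quaternary).

Step 12
Reactants: 21 tetracyclic methyl ketone
Product: 23 terminal enol triflate (C2'–C(OTf)=CH2), via potassium enolate 22 (not isolated)
Conditions: KHMDS (1.05 equiv), THF, −78 °C; PhNTf2, −78 → 0 °C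
Reagents that add atoms: N-phenylbis(trifluoromethanesulfonimide), O=S(=O)(N(c1ccccc1)S(=O)(=O)C(F)(F)F)C(F)(F)F
Why: Kinetic deprotonation of the methyl group (the least hindered acidic site) and O-triflation give the terminal enol triflate, and C2' keeps its configuration because the more substituted enolate is not formed.

Step 13
Reactants: 23 terminal enol triflate; 24 5-bromo-2-methylpent-2-ene
Product: 26 CNP0385704.1, via alkylzinc bromide 25 (not isolated)
Conditions: 24, Zn dust, LiCl, THF, 40 °C; then 23, Pd(PPh3)4 (5 mol%), THF, 50 °C
Reagents that add atoms: none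
Why: Negishi coupling, in which zinc insertion gives the primary alkylzinc bromide and zerovalent palladium couples it with the enol triflate, tolerating ketone and lactone and installing the whole side chain with its 1,1-disubstituted alkene in place.

**Compound list**

1 | (S)-(+)-carvone | C=C(C)[C@H]1CC=C(C)C(=O)C1 | starting material
2 | 5-(1-hydroperoxy-1-methoxyethyl)-2-methylcyclohex-2-en-1-one (epimers at the peroxide carbon) | COC(C)(OO)[C@H]1CC=C(C)C(=O)C1 | intermediate
3 | (S)-5-acetyl-2-methylcyclohex-2-en-1-one | CC(=O)[C@H]1CC=C(C)C(=O)C1 | intermediate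
4 | (S)-2-methyl-5-(2-methyl-1,3-dioxolan-2-yl)cyclohex-2-en-1-one | CC1(OCCO1)[C@H]2CC=C(C)C(=O)C2 | intermediate
5 | isopropenyltrimethylsilane | C=C(C)[Si](C)(C)C | starting material
6 | (1,2-dibromopropan-2-yl)trimethylsilane (racemic) | BrCC(C)(Br)[Si](C)(C)C | intermediate
7 | (E)-(1-bromoprop-1-en-2-yl)trimethylsilane | C[Si](C)(C)/C(C)=C/Br | intermediate
8 | lithium α'-enolate of 4 (C1–OLi, C1=C2) | CC1(OCCO1)[C@H]2CC=C(C)C(O[Li])=C2 | intermediate
9 | lithium dienolate of 10 (C1–OLi, C1=C2, C3=C4) | CC1(OCCO1)[C@H]2CC=C(C)C(O[Li])=C2/C=C(C)/[Si](C)(C)C | intermediate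
10 | 5,6-cis-2-methyl-5-(2-methyl-1,3-dioxolan-2-yl)-6-[(E)-2-(trimethylsilyl)prop-1-enyl]cyclohex-2-en-1-one | CC1(OCCO1)[C@H]2CC=C(C)C(=O)[C@H]2/C=C(C)/[Si](C)(C)C | intermediate
11 | 3-methylfuran-2(5H)-one | CC1=CCOC1=O | starting material
12 | tert-butyldimethyl[(3-methylfuran-2-yl)oxy]silane | Cc1ccoc1O[Si](C)(C)C(C)(C)C | intermediate
13 | C1 tert-butyldimethylsilyl enol ether with the 4-methyl-5-oxo-2,5-dihydrofuran-2-yl group on C5 (trans to the C2' and C2 substituents) | CC1(OCCO1)[C@H]2C[C@H]([C@H]3OC(=O)C(C)=C3)C(C)=C(O[Si](C)(C)C(C)(C)C)[C@H]2/C=C(C)/[Si](C)(C)C | intermediate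
14 | vinylmagnesium bromide | C=C[Mg]Br | starting material
15 | trimethylsilyl ketene acetal of the lactone after vinyl addition at C7 | CC1(OCCO1)[C@H]2C[C@H]([C@H]3OC(O[Si](C)(C)C)=C(C)[C@@H]3C=C)C(C)=C(O[Si](C)(C)C(C)(C)C)[C@H]2/C=C(C)/[Si](C)(C)C | intermediate
16 | C11 epimer of 17 (methyl cis to vinyl) | CC1(OCCO1)[C@H]2C[C@H]([C@H]3OC(=O)[C@H](C)[C@@H]3C=C)C(C)=C(O[Si](C)(C)C(C)(C)C)[C@H]2/C=C(C)/[Si](C)(C)C | intermediate
17 | C1 silyl enol ether with the all-trans 4-methyl-5-oxo-3-vinyltetrahydrofuran-2-yl lactone on C5 | CC1(OCCO1)[C@H]2C[C@H]([C@H]3OC(=O)[C@@H](C)[C@@H]3C=C)C(C)=C(O[Si](C)(C)C(C)(C)C)[C@H]2/C=C(C)/[Si](C)(C)C | intermediate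
18 | enone with the (E)-2-(trimethylsilyl)propenyl arm on C2 and the all-trans vinyl lactone on C5 | CC1(OCCO1)[C@H]2CC(=C(C)C(=O)[C@H]2/C=C(C)/[Si](C)(C)C)[C@H]3OC(=O)[C@@H](C)[C@@H]3C=C | intermediate
19 | enone with the (E)-2-iodopropenyl arm on C2 (cis to the dioxolanyl group) and the all-trans vinyl lactone on C5 | CC1(OCCO1)[C@H]2CC(=C(C)C(=O)[C@H]2/C=C(C)/I)[C@H]3OC(=O)[C@@H](C)[C@@H]3C=C | intermediate
20 | tetracyclic lactone with the C2' acetyl masked as dioxolane | CC1(OCCO1)[C@H]2C[C@@]34C(C)=C[C@@H]2C(=O)[C@]3(C)CC[C@H]5[C@H](C)C(=O)O[C@@H]54 | intermediate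
21 | tetracyclic lactone with acetyl on C2' | CC(=O)[C@H]1C[C@@]23C(C)=C[C@@H]1C(=O)[C@]2(C)CC[C@H]1[C@H](C)C(=O)O[C@@H]13 | intermediate
22 | potassium enolate of 21 at the methyl ketone (terminal) | C=C(O[K])[C@H]1C[C@@]23C(C)=C[C@@H]1C(=O)[C@]2(C)CC[C@H]1[C@H](C)C(=O)O[C@@H]13 | intermediate
23 | enol triflate of 21 (C2'–C(OTf)=CH2) | C=C(OS(=O)(=O)C(F)(F)F)[C@H]1C[C@@]23C(C)=C[C@@H]1C(=O)[C@]2(C)CC[C@H]1[C@H](C)C(=O)O[C@@H]13 | intermediate
24 | 5-bromo-2-methylpent-2-ene | CC(C)=CCCBr | starting material
25 | (4-methylpent-3-en-1-yl)zinc bromide | CC(C)=CCC[Zn]Br | intermediate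
26 | CNP0385704.1 | C=C(CCC=C(C)C)[C@H]1C[C@@]23C(C)=C[C@@H]1C(=O)[C@]2(C)CC[C@H]1[C@H](C)C(=O)O[C@@H]13 | target

**Step count and risks**

Total steps: 13. Longest linear sequence: 11 steps (steps 1, 2, 4 and 6 to 13); steps 3 and 5 make the two coupling partners.

Steps most likely to fail:

1. Step 10 (radical cascade). Process at risk: hydrogen transfer from C1' to the alkenyl radical, or hydrogen capture by the C10 radical before ring B closes, would drain material into reduced monocyclic or bicyclic products.

2. Step 6 (vinylogous Mukaiyama–Michael addition). Process at risk: poor discrimination between the endo and exo alignments of furan and enone would put the wrong configuration at C6, and the silyl triflate might also open the dioxolane. Fallback, setting out from 10 and 12 and coming back at 13, replaces kinetic control by equilibration. The unwanted adduct, the C6 epimer of 13, F1, is separated and its butenolide γ-centre is equilibrated with DBU through the 2-oxidofuran, which is safe for C2 because C1 is a silyl enol ether at this stage. The mixture is separated again and recycled, so that material is funnelled to 13.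

3. Step 4 (α'-alkenylation and protonation). Process at risk: β-hydride loss from the palladium enolate (dehydrogenation toward a phenol), enolate equilibration with coupling at the γ-carbon, or weak facial control in the protonation that sets C2. Fallback, setting out from 4 and 7 and coming back at 10, reverses the polarity of the coupling. Enolate 8 is brominated with NBS to the α'-bromo ketone F2. Bromide 7 is converted by t-BuLi and then ZnBr2 into the alkenylzinc bromide F3. A nickel-catalysed Negishi-type coupling (NiCl2·glyme, 4,4'-di-tert-butyl-2,2'-bipyridine, THF) joins them at C2 and should give mainly the trans alkenyl ketone F4. Deprotonation of F4 with LiHMDS at −78 °C and an acetic acid quench then sets C2 and gives 10.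

Further compounds
F1 | step 6 | C6 epimer of 13 | CC1(OCCO1)[C@H]2C[C@H]([C@@H]3OC(=O)C(C)=C3)C(C)=C(O[Si](C)(C)C(C)(C)C)[C@H]2/C=C(C)/[Si](C)(C)C
F2 | step 4 | trans-6-bromo-2-methyl-5-(2-methyl-1,3-dioxolan-2-yl)cyclohex-2-en-1-one | CC1(OCCO1)[C@H]2CC=C(C)C(=O)[C@@H]2Br
F3 | step 4 | (E)-[2-(trimethylsilyl)prop-1-enyl]zinc bromide | C[Si](C)(C)/C(C)=C/[Zn]Br
F4 | step 4 | C2 epimer of 10 (arm trans to the dioxolanyl group) | CC1(OCCO1)[C@H]2CC=C(C)C(=O)[C@@H]2/C=C(C)/[Si](C)(C)C
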